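Atom labels used throughout (target numbering): C1 is the ketone carbon, C2 the enone CH, C3 the enol-ether carbon (bearing O3), C4 the fully substituted sp3 carbon (bearing O4), C5 the ring CH2, C6 the allyl-bearing CH, C7 the benzylic CH2 and C8 the methyl-bearing CH of the side chain. Compound numbers are plain numerals.

## Analysis of the target

Target 17 is a cyclohex-2-enone (C1–C6) whose enol-ether carbon C3 and neighbouring sp3 carbon C4 are bridged through O3 and O4 by one methylene, so that a vinylogous ester is locked into a 1,3-dioxolane; C4 also carries the chain C8(H)(CH3)–C7H2–(3,4,5-trimethoxyphenyl) and C6 carries the allyl group. It has three stereocentres: the quaternary carbinol C4 (R), the exocyclic methine C8 (S) bonded directly to it, and C6 (R), which lies 1,3 to C4 across C5 with its allyl group on the face of O4 and opposite to C8. C6 is α to C1 and is the only enolisable position of the bicycle, so it can be corrected at the end, whereas C4 and C8 are fixed once C4 is quaternary. The sensitive groups are the acetal-bound vinylogous ester (acid can ionise C4–O4 and lead to a resorcinol; nucleophiles can add at C3), the terminal alkene (no hydrogenation, few oxidants) and the electron-rich arene. The difficulty is the C4/C8 pair: the two centres are joined by a freely rotating bond, and methyl and arylmethyl on C8 are close in size, so neither a ring nor a clear steric bias relays configuration; in addition the acetal has to be closed on O3/O4 of a system whose C2 is nucleophilic. The strategy rests on the neighbours of C4, namely the acyl carbon C3, the methylene C5 and C8. If C4 is written as the ketone of a 2-oxo ester with C3 as the ester, the C8 hydrogen lies next to a 1,2-dicarbonyl and is configurationally labile; addition of a C5 nucleophile to that ketone can then create C4 and select C8 in one event, and the new alkoxide O4 is placed to capture the acyl carbon C1.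

## Retrosynthetic reasoning

17 from 16. The last operation breaks no skeletal bond. Compound 16 is the bicycle as a mixture of C6 epimers, and C6 is its only acidic position. With O4 held near the enone plane by the dioxolane, C8 must be pseudo-axial on C4, and the allyl group is equatorial only when it is trans to C8, which is the arrangement in 17. The forward step therefore only has to equilibrate C6 without opening the acetal.

16 from 14. Both O–CH2 bonds of the acetal are cut, which gives the 4-hydroxy-1,3-dione 14. The acetal is the most fragile part of the molecule, so it is put on late. Of the two enol oxygens of 14 only O3 can be joined to O4 by a single carbon in a five-membered ring, which decides the regiochemistry. The forward reaction must bring the one-carbon unit to oxygen and keep it away from C2.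

14 from 12. The ring bond C2–C3 is cut as a Claisen (Dieckmann-type) condensation of a methyl ketone (C1 carbonyl, C2 methyl) onto an ester at C3. This is the natural place because C3 then stays at the ester oxidation level it has in the 2-oxo ester, and the 1,3-dioxygenation pattern of the ring appears directly. Only the C2 enolate can reach C3 through a six-membered transition state, and formation of the dione enolate drives the step. In 12 the tertiary O4 is masked as a trimethylsilyl ether, which is lost on work-up via 13.

12 from 9 through 11 and 10. The C1–C2 bond is cut to a methyl nucleophile and a Weinreb amide 11, and the amide is traced to the γ-lactone 9 by reconnecting C1 to O4. The lactone already holds C1, C6, C5, C4 and C3 at the right oxidation levels, so only the C2 carbon is missing. The forward steps must open the lactone selectively in the presence of the hindered ester (10), cap O4 before the γ-hydroxy amide closes back (11), and stop the methyl addition at the ketone (12).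

9 from 6 and 8 (key disconnection). The lactone is cut at C4–C5 and at O4–C1. This returns the racemic 2-oxo ester 6 and the enal 8, whose aldehyde carbon is C1, whose α-carbon is C6 with the allyl group already attached, and whose methylidene carbon is C5. A cut at C4–C8 or C4–C3 would require a secondary or acyl anion adding to a hindered ketone and would not use the lability of C8. The forward reaction has to make C5 nucleophilic (a homoenolate), add it to one face of the C4 ketone of one of the two interconverting enantiomers of 6, and let O4 acylate C1.

6 from 1 and 2; 8 from 7. The C8–C7 bond of 6 is cut as a benzylation of the stabilised enolate of 1 with 2 (giving 3), followed by hydrolysis with loss of the extra carboxyl (4, then 5) and re-esterification. Enal 8 comes from 7 by Mannich-type α-methylenation. These are short, reliable sequences from commercial materials, so the risk of the route is concentrated in the annulation.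

## Alternatives that were turned down

Alternative 1: Disconnection: the ring bonds C1–C2 and C1–C6 are both cut and C1 is taken from carbon monoxide. This leads back to the iodide A2, (4R,5E)-4-allyl-5-(iodomethylidene)-4-[(2S)-1-(3,4,5-trimethoxyphenyl)propan-2-yl]-1,3-dioxolane, in which the acetal and the enol ether already exist. Forward key step: zerovalent palladium, formed from PdCl2(PPh3)2 and Et3N, inserts into the C2–I bond; CO insertion gives an acyl–palladium species; this adds 6-exo across the terminal double bond of the allyl group on C4 (C1–C6 bond); β-hydride elimination releases the cross-conjugated 6-methylidene enone A1.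
- For it: the acid- and nucleophile-sensitive dioxolane is in place before the carbocycle is formed, so no late acetalisation is needed. On this point it is stronger than the chosen route.
- Against it: the step creates no stereocentre, so C4 and C8 must both be made beforehand in an acyclic precursor of A2, which is the hard part of the molecule. The stereodefined exocyclic (E)-iodo enol ether of A2 is itself demanding. A1 still lacks two carbons of the allyl group and needs a vinyl conjugate addition to its exocyclic methylene; as a doubly activated dienone it can oligomerise or be isomerised by palladium hydride to the endocyclic dienone first.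
- Comparison: in exchange for a late acetalisation, the chosen route forms C4 and C8 in its ring-forming step, carries the allyl group in intact and avoids pressurised CO. Alternative 1 would be longer once the synthesis of A2 is counted.

Alternative 2: Disconnection: C4–C5 and C2–C3, the same two ring bonds as in the chosen route, but made in one flask from the dioxolanone A4, (2R,5R)-2-tert-butyl-5-[(2S)-1-(3,4,5-trimethoxyphenyl)propan-2-yl]-1,3-dioxolan-4-one, and the enone A5, 3-methylidenehex-5-en-2-one. Forward key step: the lithium enolate of A4 adds through C4 to the methylidene carbon of A5 on the face away from the tert-butyl group; the enolate so formed lies toward C6 and must relay to the methyl side; C2 then attacks the acetal carbonyl C3 and expels the acetal fragment. The product is the hydroxy dione A3, (4R,6R)-6-allyl-4-hydroxy-4-[(2S)-1-(3,4,5-trimethoxyphenyl)propan-2-yl]cyclohexane-1,3-dione, which is the 6R epimer of 14.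
- For it: C4 is set by a well-understood cyclic template, which is more secure than a new carbene-catalysed resolution, and the dione is reached four steps sooner. On both points it is stronger.
- Against it: C8 is not addressed by the key step. A4 needs a hydroxy acid that is already pure at both C4 and C8, which costs several chiral-pool steps. A5 is a polymerisation-prone α-methylidene ketone. The enolate relay from C6 to C2 competes with proton quench and retro-Michael cleavage, and the Claisen step must attack a carbonyl flanked by the new quaternary centre.
- Comparison: the chosen route draws C8 from a cheap racemate by catalysis and uses simple building blocks, and it pays with a stepwise lactone-to-dione passage. The endgame (acetalisation, C6) would be identical.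

Alternative 3: Disconnection: O4–CH2 and O3–C3, which leads to the para-quinol A7, 4-hydroxy-4-[(2S)-1-(3,4,5-trimethoxyphenyl)propan-2-yl]cyclohexa-2,5-dien-1-one. Forward key step: a chiral phosphoric acid promotes hemiformal formation between the tertiary hydroxyl and formaldehyde, and the hemiformal oxygen adds 5-exo-trig to the β-carbon of one of the two enone arms. The product is the cis-fused A6, cis-7a-[(2S)-1-(3,4,5-trimethoxyphenyl)propan-2-yl]-3a,4-dihydro-1,3-benzodioxol-5(7aH)-one.
- For it: the dioxolane is made directly and catalytically from a flat precursor available by oxidative dearomatisation of a para-alkylphenol. This is the shortest access to the acetal and clearly stronger than the late bis-alkylation of the chosen route.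
- Against it: because C8 is already stereogenic in A7, the two enone arms are diastereotopic; C8 must be made first and the catalyst then works with or against it. A6 has the wrong oxidation pattern: C3 is an sp3 β-alkoxy ketone carbon and the C5=C6 enone remains. Reaching the target still needs reduction and allylation at C6 and dehydrogenation of C2–C3, while the β-alkoxy ketone can revert by retro-oxa-Michael and the quinol can undergo acid-induced dienone–phenol rearrangement.
- Comparison: the chosen route delivers the 1,3-dione oxidation level and the allyl group directly and sets C8 catalytically. It is weaker only in how the acetal is formed.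

Key step: step 5

Remark: C6 is not controlled before the last step; compounds 9–16 are therefore expected as mixtures of the two C6 epimers, are carried on without separation, and are named and drawn with that centre left open.

## Route

Step 1
Reactants: 1 diethyl oxalpropionate (diethyl 2-methyl-3-oxobutanedioate); 2 3,4,5-trimethoxybenzyl chloride
Product: 3 diethyl 2-methyl-3-oxo-2-(3,4,5-trimethoxybenzyl)butanedioate (racemic)
Conditions: NaH, THF, 0 °C; then 2, NaI (cat.), reflux
Reagents that add atoms: none
Why: C-alkylation of the doubly stabilised sodium enolate of a β-keto ester with a benzylic halide (activated in situ by Finkelstein exchange); the tight ion pair in THF favours carbon over oxygen, and the absence of free alkoxide avoids retro-Claisen loss of the oxalyl group from the quaternary product.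

Step 2
Reactants: 3 diethyl 2-methyl-3-oxo-2-(3,4,5-trimethoxybenzyl)butanedioate
Product: 5 3-methyl-2-oxo-4-(3,4,5-trimethoxyphenyl)butanoic acid (racemic), via keto diacid 4 (not isolated)
Conditions: 2 M aq. HCl/AcOH, 85 °C
Reagents that add atoms: water, O
Why: Acid hydrolysis of both esters followed by decarboxylation of the β-keto acid through its cyclic transition state, the classical ketonic cleavage of an alkylated oxalyl ester; the α-keto acid does not decarboxylate and the aryl methyl ethers are stable to dilute acid, and the temperature is kept moderate so that the activated ketone does not cyclise onto the electron-rich ring.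

Step 3
Reactants: 5 3-methyl-2-oxo-4-(3,4,5-trimethoxyphenyl)butanoic acid
Product: 6 ethyl 3-methyl-2-oxo-4-(3,4,5-trimethoxyphenyl)butanoate (racemic)
Conditions: EtOH, H2SO4 (cat.), reflux; aq. NaHCO3 work-up
Reagents that add atoms: ethanol, CCO
Why: Fischer esterification, which is fast for α-keto acids because the neighbouring carbonyl activates the carboxyl group; any hemiketal reverts on aqueous work-up.

Step 4
Reactants: 7 pent-4-enal
Product: 8 2-methylidenepent-4-enal
Conditions: 37% aq. CH2O, pyrrolidine (10 mol%), EtCO2H (10 mol%), i-PrOH, 40 °C; distilled and used fresh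
Reagents that add atoms: formaldehyde, C=O
Why: Mannich α-methylenation: the pyrrolidine enamine of the aldehyde adds to the formaldehyde-derived iminium ion and the β-amino aldehyde eliminates the amine to give the 2-substituted acrolein; short reaction time limits migration of the skipped double bond.

Step 5
Reactants: 6 ethyl 3-methyl-2-oxo-4-(3,4,5-trimethoxyphenyl)butanoate (racemic); 8 2-methylidenepent-4-enal
Product: 9 ethyl (2R)-5-oxo-4-(prop-2-en-1-yl)-2-[(2S)-1-(3,4,5-trimethoxyphenyl)propan-2-yl]oxolane-2-carboxylate (both C6 epimers)
Conditions: 2-mesityl-5a,10b-dihydro-4H,6H-indeno[2,1-b][1,2,4]triazolo[4,3-d][1,4]oxazin-2-ium chloride ((5aS,10bR) or (5aR,10bS), the enantiomer that gives 2R; 15 mol%), DBU (20 mol%), 4 Å molecular sieves, THF, 25 °C, slow addition of 8 (2 equiv)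
Reagents that add atoms: none
Why: Proposed new method: the carbene formed from the triazolium salt adds to the aldehyde of 8 and proton transfer gives the Breslow intermediate, whose terminal carbon C5 is nucleophilic; C5 adds to the ketone carbon C4 of 6, the enol azolium is protonated at C6 to the acyl azolium, and the tertiary alkoxide O4 acylates C1 in a 5-exo-trig closure that forms the lactone and releases the carbene. The closest known reaction type is the carbene-catalysed homoenolate annulation of β-substituted enals with α-keto esters to γ-butyrolactones, including its dynamic kinetic version with racemic β-halo α-keto esters; new here are the β-unsubstituted, α-branched enal and a keto ester whose labile centre carries only alkyl groups. C4 is controlled by the catalyst: the aminoindane backbone and the N-mesityl group leave one face of the homoenolate open, and hydrogen bonding of the Breslow hydroxyl to the ketone oxygen fixes the ketone face presented to it. C8 is controlled by dynamic kinetic resolution: its hydrogen is acidified by the 1,2-dicarbonyl, DBU interconverts the enantiomers of 6 through the enol, and the catalyst is expected to turn over the enantiomer that places the small methyl group, not the arylmethyl arm, toward its aminoindane wall. C6 arises from an unselective protonation and is deliberately left open. The step needs homoenolate rather than acyl-anion reactivity, which N-mesityl triazolium catalysts favour, and attack on the keto ester rather than on a second molecule of 8, which slow addition of 8 supports. It also needs racemisation of 6 to be faster than C–C bond formation, which the hindered ketone and the amidine base make plausible.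

Step 6
Reactants: 9 ethyl (2R)-5-oxo-4-(prop-2-en-1-yl)-2-[(2S)-1-(3,4,5-trimethoxyphenyl)propan-2-yl]oxolane-2-carboxylate
Product: 10 ethyl (2R)-2-hydroxy-4-[methoxy(methyl)carbamoyl]-2-[(2S)-1-(3,4,5-trimethoxyphenyl)propan-2-yl]hept-6-enoate (both C6 epimers)
Conditions: MeNH(OMe)·HCl, i-PrMgCl, THF, −20 → 0 °C; aq. NH4Cl, cold; crude used at once
Reagents that add atoms: N,O-dimethylhydroxylamine hydrochloride, CNOC.Cl
Why: Weinreb aminolysis of the lactone by the chloromagnesium amide; the lactone carbonyl C1 is far more reactive than the ethyl ester on the fully substituted C4, and under the basic conditions the magnesium alkoxide cannot close back.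

Step 7
Reactants: 10 ethyl (2R)-2-hydroxy-4-[methoxy(methyl)carbamoyl]-2-[(2S)-1-(3,4,5-trimethoxyphenyl)propan-2-yl]hept-6-enoate
Product: 11 ethyl (2R)-4-[methoxy(methyl)carbamoyl]-2-[(2S)-1-(3,4,5-trimethoxyphenyl)propan-2-yl]-2-[(trimethylsilyl)oxy]hept-6-enoate (both C6 epimers)
Conditions: Me3SiOTf, 2,6-lutidine, CH2Cl2, −78 °C
Reagents that add atoms: trimethylsilyl trifluoromethanesulfonate, C[Si](C)(C)OS(=O)(=O)C(F)(F)F
Why: Silylation of a hindered tertiary alcohol with a silyl triflate, fast at low temperature; capping O4 stops relactonisation of the γ-hydroxy amide and keeps the alkoxide out of the Grignard step.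

Step 8
Reactants: 11 ethyl (2R)-4-[methoxy(methyl)carbamoyl]-2-[(2S)-1-(3,4,5-trimethoxyphenyl)propan-2-yl]-2-[(trimethylsilyl)oxy]hept-6-enoate
Product: 12 ethyl (2R)-4-acetyl-2-[(2S)-1-(3,4,5-trimethoxyphenyl)propan-2-yl]-2-[(trimethylsilyl)oxy]hept-6-enoate (both C6 epimers)
Conditions: MeMgBr, THF, −20 → 0 °C; aq. NH4Cl
Reagents that add atoms: methylmagnesium bromide, C[Mg]Br
Why: Weinreb ketone synthesis: the chelated tetrahedral adduct survives until work-up, so addition stops at the methyl ketone (C2 introduced), and the ester on the quaternary, silyloxy-bearing C4 is too hindered to react at this temperature.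

Step 9
Reactants: 12 ethyl (2R)-4-acetyl-2-[(2S)-1-(3,4,5-trimethoxyphenyl)propan-2-yl]-2-[(trimethylsilyl)oxy]hept-6-enoate
Product: 14 (4R)-6-allyl-4-hydroxy-4-[(2S)-1-(3,4,5-trimethoxyphenyl)propan-2-yl]cyclohexane-1,3-dione (both C6 epimers), via silyloxy dione 13 (not isolated)
Conditions: KOt-Bu (2.5 equiv), THF (0.02 M), 0 → 25 °C; then 1 M aq. HCl, THF, 0 °C, brief
Reagents that add atoms: none
Why: Claisen (Dieckmann-type) condensation: of the two ketone enolates only the methyl-derived C2 enolate can reach the ester C3 through a six-membered transition state (the C6 enolate would give a four-membered ring), and deprotonation of the 1,3-dione makes the closure irreversible; the cold acidic work-up protonates the dione and cleaves the labile tertiary silyl ether, and it is kept short because acid can dehydrate 14 to a resorcinol.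

Step 10
Reactants: 14 (4R)-6-allyl-4-hydroxy-4-[(2S)-1-(3,4,5-trimethoxyphenyl)propan-2-yl]cyclohexane-1,3-dione
Product: 16 (7aR)-6-allyl-7a-[(2S)-1-(3,4,5-trimethoxyphenyl)propan-2-yl]-7,7a-dihydro-1,3-benzodioxol-5(6H)-one (both C6 epimers), via chloromethyl ether 15 (not isolated)
Conditions: NaH (2.05 equiv), BrCH2Cl (1.5 equiv), DMF, 0 → 25 °C
Reagents that add atoms: bromochloromethane, ClCBr
Why: Double Williamson-type methylene acetal formation: in the dianion the tertiary alkoxide O4 is by far the strongest nucleophile and displaces bromide, and the resulting chloromethyl ether alkylates the dione enolate on oxygen, as α-chloro ethers do with 1,3-dione enolates. Only O3 is within reach for a five-membered ring, which fixes the regiochemistry and leaves C1 as the ketone.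

Step 11
Reactants: 16 (7aR)-6-allyl-7a-[(2S)-1-(3,4,5-trimethoxyphenyl)propan-2-yl]-7,7a-dihydro-1,3-benzodioxol-5(6H)-one (both C6 epimers)
Product: 17 (6R,7aR)-6-allyl-7a-[(2S)-1-(3,4,5-trimethoxyphenyl)propan-2-yl]-7,7a-dihydro-1,3-benzodioxol-5(6H)-one
Conditions: KOt-Bu (0.2 equiv), t-BuOH/THF, 25 °C; AcOH quench
Reagents that add atoms: none
Why: Thermodynamic epimerisation through the C6 enolate, the only enolisable position of the vinylogous ester; the dioxolane holds O4 near the enone plane and C8 pseudo-axial, so the allyl group is equatorial only when trans to C8 (6R), and the bulky, poorly nucleophilic base is chosen so that it does not add at C3.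

## Compound list

1 | diethyl oxalpropionate (diethyl 2-methyl-3-oxobutanedioate) | CCOC(=O)C(C)C(=O)C(=O)OCC | starting material
2 | 3,4,5-trimethoxybenzyl chloride | COc1cc(CCl)cc(OC)c1OC | starting material
3 | diethyl 2-methyl-3-oxo-2-(3,4,5-trimethoxybenzyl)butanedioate (racemic) | CCOC(=O)C(=O)C(C)(Cc1cc(OC)c(OC)c(OC)c1)C(=O)OCC | intermediate
4 | 2-methyl-3-oxo-2-(3,4,5-trimethoxybenzyl)butanedioic acid (racemic) | OC(=O)C(=O)C(C)(Cc1cc(OC)c(OC)c(OC)c1)C(=O)O | intermediate (not isolated)
5 | 3-methyl-2-oxo-4-(3,4,5-trimethoxyphenyl)butanoic acid (racemic) | OC(=O)C(=O)C(C)Cc1cc(OC)c(OC)c(OC)c1 | intermediate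
6 | ethyl 3-methyl-2-oxo-4-(3,4,5-trimethoxyphenyl)butanoate (racemic) | CCOC(=O)C(=O)C(C)Cc1cc(OC)c(OC)c(OC)c1 | intermediate
7 | pent-4-enal | C=CCCC=O | starting material
8 | 2-methylidenepent-4-enal | C=CCC(=C)C=O | intermediate
9 | ethyl (2R)-5-oxo-4-(prop-2-en-1-yl)-2-[(2S)-1-(3,4,5-trimethoxyphenyl)propan-2-yl]oxolane-2-carboxylate (C6 epimer mixture) | O=C1O[C@@](C(=O)OCC)([C@@H](C)Cc2cc(OC)c(OC)c(OC)c2)CC1CC=C | intermediate
10 | ethyl (2R)-2-hydroxy-4-[methoxy(methyl)carbamoyl]-2-[(2S)-1-(3,4,5-trimethoxyphenyl)propan-2-yl]hept-6-enoate (C6 epimer mixture) | CCOC(=O)[C@@](O)(CC(CC=C)C(=O)N(C)OC)[C@@H](C)Cc1cc(OC)c(OC)c(OC)c1 | intermediate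
11 | ethyl (2R)-4-[methoxy(methyl)carbamoyl]-2-[(2S)-1-(3,4,5-trimethoxyphenyl)propan-2-yl]-2-[(trimethylsilyl)oxy]hept-6-enoate (C6 epimer mixture) | CCOC(=O)[C@@](O[Si](C)(C)C)(CC(CC=C)C(=O)N(C)OC)[C@@H](C)Cc1cc(OC)c(OC)c(OC)c1 | intermediate
12 | ethyl (2R)-4-acetyl-2-[(2S)-1-(3,4,5-trimethoxyphenyl)propan-2-yl]-2-[(trimethylsilyl)oxy]hept-6-enoate (C6 epimer mixture) | CCOC(=O)[C@@](O[Si](C)(C)C)(CC(CC=C)C(C)=O)[C@@H](C)Cc1cc(OC)c(OC)c(OC)c1 | intermediate
13 | (4R)-6-allyl-4-[(2S)-1-(3,4,5-trimethoxyphenyl)propan-2-yl]-4-[(trimethylsilyl)oxy]cyclohexane-1,3-dione (C6 epimer mixture) | C=CCC1C[C@@](O[Si](C)(C)C)([C@@H](C)Cc2cc(OC)c(OC)c(OC)c2)C(=O)CC1=O | intermediate (not isolated)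
14 | (4R)-6-allyl-4-hydroxy-4-[(2S)-1-(3,4,5-trimethoxyphenyl)propan-2-yl]cyclohexane-1,3-dione (C6 epimer mixture) | C=CCC1C[C@@](O)([C@@H](C)Cc2cc(OC)c(OC)c(OC)c2)C(=O)CC1=O | intermediate
15 | (4R)-6-allyl-4-(chloromethoxy)-4-[(2S)-1-(3,4,5-trimethoxyphenyl)propan-2-yl]cyclohexane-1,3-dione (C6 epimer mixture, present as its sodium enolate) | C=CCC1C[C@@](OCCl)([C@@H](C)Cc2cc(OC)c(OC)c(OC)c2)C(=O)CC1=O | intermediate (not isolated)
16 | (7aR)-6-allyl-7a-[(2S)-1-(3,4,5-trimethoxyphenyl)propan-2-yl]-7,7a-dihydro-1,3-benzodioxol-5(6H)-one (C6 epimer mixture) | C=CCC1C[C@]2([C@@H](C)Cc3cc(OC)c(OC)c(OC)c3)OCOC2=CC1=O | intermediate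
17 | (6R,7aR)-6-allyl-7a-[(2S)-1-(3,4,5-trimethoxyphenyl)propan-2-yl]-7,7a-dihydro-1,3-benzodioxol-5(6H)-one | C=CC[C@@H]1C[C@]2([C@@H](C)Cc3cc(OC)c(OC)c(OC)c3)OCOC2=CC1=O | target

## Step count and least certain steps

Total step count: 11. Longest linear sequence: 10 steps (steps 1–3 and 5–11); step 4 is the one-step side branch.

Step 5 (key step, proposed new method). The most likely failure is weak discrimination between the two interconverting enantiomers of 6 in the C–C bond-forming event. Methyl and arylmethyl on C8 present almost the same bulk to the incoming homoenolate, so C4 could form with good face selectivity while C8 is not resolved. A second failure is diversion of 8, whose β-carbon is unhindered and whose skipped diene is base-sensitive: conjugate addition of the carbene, self-annulation, or migration of the double bond into conjugation.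

The fallback uses known chemistry, sets out from 6 and returns at 9.
- Racemic 6 is reduced under dynamic kinetic conditions with an (R)-selective ketoreductase from a commercial panel (NADP+, glucose, glucose dehydrogenase, phosphate buffer pH 7.5–8, 30 °C). An enzyme pocket distinguishes methyl from arylmethyl readily. This gives ethyl (2R,3S)-2-hydroxy-3-methyl-4-(3,4,5-trimethoxyphenyl)butanoate F1; any C8-epimeric hydroxy ester is separable and can be oxidised back to 6.
- Saponification (LiOH, THF/H2O) gives (2R,3S)-2-hydroxy-3-methyl-4-(3,4,5-trimethoxyphenyl)butanoic acid F2.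
- Acetalisation with pivalaldehyde (TsOH cat., pentane, azeotropic removal of water) gives the cis acetal (2R,5R)-2-tert-butyl-5-[(2S)-1-(3,4,5-trimethoxyphenyl)propan-2-yl]-1,3-dioxolan-4-one F3.
- Enolisation with LiN(i-Pr)2 (THF, −78 °C) and alkylation with ethyl 2-(bromomethyl)acrylate occurs trans to the tert-butyl group, that is with retention at C4 (self-regeneration of the stereocentre). This gives (2R,5R)-2-tert-butyl-5-[2-(ethoxycarbonyl)prop-2-en-1-yl]-5-[(2S)-1-(3,4,5-trimethoxyphenyl)propan-2-yl]-1,3-dioxolan-4-one F4.
- TsOH in EtOH at reflux cleaves the acetal and closes the lactone to ethyl (2R)-4-methylidene-5-oxo-2-[(2S)-1-(3,4,5-trimethoxyphenyl)propan-2-yl]oxolane-2-carboxylate F5.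
- Conjugate addition of CH2=CHMgBr with CuBr·SMe2 (cat.) and Me3SiCl (THF, −78 °C) to the exocyclic methylene completes the allyl group and gives 9.

Step 10. The most likely failure is alkylation of the ambident dione enolate at C2 or at O1 before the hindered alkoxide O4 has reacted. This leads to C-methylenation and intermolecular methylene-bridged material, because dihalomethanes are slow electrophiles and C2 of a 1,3-dione is strongly nucleophilic.

The fallback brings the acetal carbon in on O4 before the ring is closed; it sets out from 10 and returns at 16.
- Crude 10 is protected with MeOCH2Cl, i-Pr2NEt and NaI (cat.) in CH2Cl2 to give ethyl (2R)-2-(methoxymethoxy)-4-[methoxy(methyl)carbamoyl]-2-[(2S)-1-(3,4,5-trimethoxyphenyl)propan-2-yl]hept-6-enoate F6.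
- MeMgBr (THF, −20 °C) gives ethyl (2R)-4-acetyl-2-(methoxymethoxy)-2-[(2S)-1-(3,4,5-trimethoxyphenyl)propan-2-yl]hept-6-enoate F7.
- KOt-Bu (THF) closes (4R)-6-allyl-4-(methoxymethoxy)-4-[(2S)-1-(3,4,5-trimethoxyphenyl)propan-2-yl]cyclohexane-1,3-dione F8.
- Me3SiOTf with 2,2'-bipyridyl (CH2Cl2, 0 °C) ionises the methoxymethyl ether, and the enol oxygen O3 captures the resulting electrophile in a five-membered closure with loss of methanol, giving 16.

Step 11. The most likely failure is incomplete convergence at C6, because the free-energy gap between the two ring epimers may be small. Slow addition of butoxide at C3, with opening of the acetal, is a lesser concern.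

The fallback replaces thermodynamic control by kinetic control; it sets out from 16 and returns at 17. LiN(i-Pr)2 (THF, −78 °C) converts 16 irreversibly into lithium (7aR)-6-allyl-7a-[(2S)-1-(3,4,5-trimethoxyphenyl)propan-2-yl]-7,7a-dihydro-1,3-benzodioxol-5-olate F9. Cold protonation with a small donor (AcOH) is intended to deliver hydrogen axially on the C8 face to give 17. The facial preference of this protonation is uncertain, so a chiral proton donor of either hand would be tried if the substrate bias runs the wrong way. The epimers are diastereomers, so the minor one can be separated and returned to the enolate.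

Step 6 (with step 7). The most likely failure is relactonisation of the γ-hydroxy amide with loss of the amine during work-up or before silylation is complete. The free tertiary hydroxyl sits five atoms from an activated amide carbonyl, and the substitution on C4 favours ring closure.

The fallback avoids isolating any hydroxy amide and drops the protecting group; it sets out from 9 and returns at 14. The aminolysis mixture of step 6 (chloromagnesium alkoxide of 10) is treated directly with MeMgBr at −20 → 0 °C to give ethyl (2R)-4-acetyl-2-hydroxy-2-[(2S)-1-(3,4,5-trimethoxyphenyl)propan-2-yl]hept-6-enoate F10, which will sit largely as its cyclic hemiketal. F10 is cyclised as the alkoxide–enolate dianion with KOt-Bu (3 equiv, THF) and gives 14 after cold acidic work-up.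

## Further compounds

F1 | step 5 | ethyl (2R,3S)-2-hydroxy-3-methyl-4-(3,4,5-trimethoxyphenyl)butanoate | CCOC(=O)[C@H](O)[C@@H](C)Cc1cc(OC)c(OC)c(OC)c1
F2 | step 5 | (2R,3S)-2-hydroxy-3-methyl-4-(3,4,5-trimethoxyphenyl)butanoic acid | OC(=O)[C@H](O)[C@@H](C)Cc1cc(OC)c(OC)c(OC)c1
F3 | step 5 | (2R,5R)-2-tert-butyl-5-[(2S)-1-(3,4,5-trimethoxyphenyl)propan-2-yl]-1,3-dioxolan-4-one | CC(C)(C)[C@H]1OC(=O)[C@H](O1)[C@@H](C)Cc2cc(OC)c(OC)c(OC)c2
F4 | step 5 | (2R,5R)-2-tert-butyl-5-[2-(ethoxycarbonyl)prop-2-en-1-yl]-5-[(2S)-1-(3,4,5-trimethoxyphenyl)propan-2-yl]-1,3-dioxolan-4-one | CC(C)(C)[C@H]1OC(=O)[C@@](O1)(CC(=C)C(=O)OCC)[C@@H](C)Cc2cc(OC)c(OC)c(OC)c2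
F5 | step 5 | ethyl (2R)-4-methylidene-5-oxo-2-[(2S)-1-(3,4,5-trimethoxyphenyl)propan-2-yl]oxolane-2-carboxylate | O=C1O[C@@](C(=O)OCC)([C@@H](C)Cc2cc(OC)c(OC)c(OC)c2)CC1=C
F6 | step 10 | ethyl (2R)-2-(methoxymethoxy)-4-[methoxy(methyl)carbamoyl]-2-[(2S)-1-(3,4,5-trimethoxyphenyl)propan-2-yl]hept-6-enoate (C6 epimer mixture) | CCOC(=O)[C@@](OCOC)(CC(CC=C)C(=O)N(C)OC)[C@@H](C)Cc1cc(OC)c(OC)c(OC)c1
F7 | step 10 | ethyl (2R)-4-acetyl-2-(methoxymethoxy)-2-[(2S)-1-(3,4,5-trimethoxyphenyl)propan-2-yl]hept-6-enoate (C6 epimer mixture) | CCOC(=O)[C@@](OCOC)(CC(CC=C)C(C)=O)[C@@H](C)Cc1cc(OC)c(OC)c(OC)c1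
F8 | step 10 | (4R)-6-allyl-4-(methoxymethoxy)-4-[(2S)-1-(3,4,5-trimethoxyphenyl)propan-2-yl]cyclohexane-1,3-dione (C6 epimer mixture) | C=CCC1C[C@@](OCOC)([C@@H](C)Cc2cc(OC)c(OC)c(OC)c2)C(=O)CC1=O
F9 | step 11 | lithium (7aR)-6-allyl-7a-[(2S)-1-(3,4,5-trimethoxyphenyl)propan-2-yl]-7,7a-dihydro-1,3-benzodioxol-5-olate | [Li+].[O-]C1=C(CC=C)C[C@]2([C@@H](C)Cc3cc(OC)c(OC)c(OC)c3)OCOC2=C1
F10 | step 6 | ethyl (2R)-4-acetyl-2-hydroxy-2-[(2S)-1-(3,4,5-trimethoxyphenyl)propan-2-yl]hept-6-enoate (C6 epimer mixture) | CCOC(=O)[C@@](O)(CC(CC=C)C(C)=O)[C@@H](C)Cc1cc(OC)c(OC)c(OC)c1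
A1 | alternative 1 | (7aR)-6-methylidene-7a-[(2S)-1-(3,4,5-trimethoxyphenyl)propan-2-yl]-7,7a-dihydro-1,3-benzodioxol-5(6H)-one | C=C1C[C@]2([C@@H](C)Cc3cc(OC)c(OC)c(OC)c3)OCOC2=CC1=O
A2 | alternative 1 | (4R,5E)-4-allyl-5-(iodomethylidene)-4-[(2S)-1-(3,4,5-trimethoxyphenyl)propan-2-yl]-1,3-dioxolane | I/C=C1/OCO[C@]1(CC=C)[C@@H](C)Cc2cc(OC)c(OC)c(OC)c2
A3 | alternative 2 | (4R,6R)-6-allyl-4-hydroxy-4-[(2S)-1-(3,4,5-trimethoxyphenyl)propan-2-yl]cyclohexane-1,3-dione | C=CC[C@@H]1C[C@@](O)([C@@H](C)Cc2cc(OC)c(OC)c(OC)c2)C(=O)CC1=O
A4 | alternative 2 | (2R,5R)-2-tert-butyl-5-[(2S)-1-(3,4,5-trimethoxyphenyl)propan-2-yl]-1,3-dioxolan-4-one | CC(C)(C)[C@H]1OC(=O)[C@H](O1)[C@@H](C)Cc2cc(OC)c(OC)c(OC)c2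
A5 | alternative 2 | 3-methylidenehex-5-en-2-one | C=CCC(=C)C(C)=O
A6 | alternative 3 | cis-7a-[(2S)-1-(3,4,5-trimethoxyphenyl)propan-2-yl]-3a,4-dihydro-1,3-benzodioxol-5(7aH)-one | O=C1C=C[C@]2([C@@H](C)Cc3cc(OC)c(OC)c(OC)c3)OCO[C@@H]2C1
A7 | alternative 3 | 4-hydroxy-4-[(2S)-1-(3,4,5-trimethoxyphenyl)propan-2-yl]cyclohexa-2,5-dien-1-one | O=C1C=CC(O)(C=C1)[C@@H](C)Cc2cc(OC)c(OC)c(OC)c2
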